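The route rests on one disconnection: the oxolane O–C9 bond (C19 chain numbering: ring O, C6, C7, C8, C9; carbinol C10) is traced back to a six-membered pyranoside whose ring oxygen sits on C10. The key step exploits the vicinal, oxygen-bearing pair C9 (ring) and C10 (exocyclic): methanolysis of a C9 triflate shifts the ring oxygen from C10 to C9, contracts the oxane to the 2,5-trans oxolane, inverts C9 and releases C10 as a dimethyl acetal in one operation. Its precursor is a methyl pyranoside with equatorial OMe (C10), OTf (C9) and pentyl (C6) and an axial silyl ether (C7), made from a furyl carbinol by Achmatowicz rearrangement.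

Key step: step 10

Remarks on the chemistry
- Chain numbering is used throughout: pentyl C1–C5, ring carbons C6–C9, carbinol C10, alkenyl chain C11–C19; the target is (6S,7S,9R,10R).
- 2-Hexanoylfuran is taken as a purchasable starting material (it is sold as a flavour chemical).
- In step 3 the antipode of benzotetramisole is the one matched to the lactol epimer with the C10 oxygen cis to the pentyl group; one trial with each antipode fixes the choice.

Step 1
Reactants: 1 2-hexanoylfuran [1-(furan-2-yl)hexan-1-one]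
Product: 2 (S)-1-(furan-2-yl)hexan-1-ol
Conditions: RuCl(p-cymene)[(S,S)-TsDPEN] (0.5 mol %), HCO2H/Et3N (5:2), rt
Reagents that add atoms: none
Why: Noyori asymmetric transfer hydrogenation: the furyl ring takes the aryl position in the CH/π-organised hydride-transfer transition state, so the (S,S) catalyst should give the (S)-carbinol as it does with aryl alkyl ketones, and this sets C6.

Step 2
Reactants: 2 (S)-1-(furan-2-yl)hexan-1-ol
Product: 4 (2S)-6-hydroxy-2-pentyl-2H-pyran-3(6H)-one, via (S,Z)-5-hydroxy-4-oxodec-2-enal 3 (not isolated)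
Conditions: NBS, NaHCO3, NaOAc, THF/H2O (4:1), 0 °C
Reagents that add atoms: water, O
Why: Achmatowicz rearrangement: bromonium-induced hydration of the furan at C10 opens it to the Z-ene-dione 3, whose C6 hydroxyl closes onto the C10 aldehyde to give the pyranone lactol without touching C6.

Step 3
Reactants: 4 (2S)-6-hydroxy-2-pentyl-2H-pyran-3(6H)-one
Product: 5 (2R,6S)-5-oxo-6-pentyl-5,6-dihydro-2H-pyran-2-yl 2-methylpropanoate (acyloxy and pentyl cis)
Conditions: (i-PrCO)2O, i-Pr2NEt, benzotetramisole (5 mol %, cis-selective antipode), CHCl3, 0 °C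
Reagents that add atoms: isobutyric anhydride, CC(C)C(=O)OC(=O)C(C)C
Why: Dynamic kinetic diastereoselective acylation by chiral isothiourea acyl-transfer catalysis: the lactol epimers interconvert through 3 while the catalyst acylates only the epimer it matches, so C10 is set by the catalyst (acyloxy cis to pentyl) and not by the anomeric preference for trans.

Step 4
Reactants: 5 (2R,6S)-5-oxo-6-pentyl-5,6-dihydro-2H-pyran-2-yl 2-methylpropanoate; 6 methanol
Product: 7 (2S,6S)-6-methoxy-2-pentyl-2H-pyran-3(6H)-one (methoxy and pentyl cis)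
Conditions: Pd2(dba)3·CHCl3 (2.5 mol %), PPh3 (10 mol %), MeOH (3 equiv), CH2Cl2, 0 °C
Reagents that add atoms: none
Why: Pd(0)-catalysed allylic substitution (Tsuji–Trost O-glycosylation): ionisation of the ester anti to palladium and attack of methanol on the π-allyl complex anti to palladium amount to a double inversion, so the cis configuration at C10 is carried over with retention.

Step 5
Reactants: 7 (2S,6S)-6-methoxy-2-pentyl-2H-pyran-3(6H)-one
Product: 8 (2S,5S,6S)-5-(benzyloxy)-6-methoxy-2-pentyloxan-3-one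
Conditions: BnOH (5 equiv), t-BuOK (10 mol %), THF, −20 → 0 °C; AcOH quench
Reagents that add atoms: benzyl alcohol, OCc1ccccc1
Why: Base-catalysed oxa-Michael addition: benzyl oxide adds to the enone β-carbon C9 on the face opposite the C10 methoxy and C6 pentyl groups, and since the reversible addition also ends in the chair with OBn, OMe and pentyl all equatorial, kinetic and thermodynamic preference agree on the new C9 centre.

Step 6
Reactants: 8 (2S,5S,6S)-5-(benzyloxy)-6-methoxy-2-pentyloxan-3-one
Product: 9 (2S,3S,5S,6S)-5-(benzyloxy)-6-methoxy-2-pentyloxan-3-ol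
Conditions: L-Selectride, THF, −78 °C; then H2O
Reagents that add atoms: none
Why: Ketone reduction with a bulky trialkylborohydride: L-Selectride attacks the C7 carbonyl along the equatorial trajectory and so should give the axial alcohol cis to the pentyl group (7S).

Step 7
Reactants: 9 (2S,3S,5S,6S)-5-(benzyloxy)-6-methoxy-2-pentyloxan-3-ol
Product: 10 {[(2S,3S,5S,6S)-5-(benzyloxy)-6-methoxy-2-pentyloxan-3-yl]oxy}(tert-butyl)dimethylsilane
Conditions: TBSOTf, 2,6-lutidine, CH2Cl2, 0 °C
Reagents that add atoms: tert-butyldimethylsilyl trifluoromethanesulfonate, CC(C)(C)[Si](C)(C)OS(=O)(=O)C(F)(F)F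
Why: Silylation of a hindered axial secondary alcohol with the silyl triflate and a hindered base; no stereocentre is touched.

Step 8
Reactants: 10 {[(2S,3S,5S,6S)-5-(benzyloxy)-6-methoxy-2-pentyloxan-3-yl]oxy}(tert-butyl)dimethylsilane
Product: 11 (2S,3S,5S,6S)-5-[(tert-butyldimethylsilyl)oxy]-2-methoxy-6-pentyloxan-3-ol
Conditions: H2 (1 atm), Pd/C, EtOAc, rt
Reagents that add atoms: none
Why: Hydrogenolysis of the benzyl ether over palladium frees the C9 hydroxyl, while the silyl ether and the methyl acetal are inert in neutral ethyl acetate.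

Step 9
Reactants: 11 (2S,3S,5S,6S)-5-[(tert-butyldimethylsilyl)oxy]-2-methoxy-6-pentyloxan-3-ol
Product: 12 (2S,3S,5S,6S)-5-[(tert-butyldimethylsilyl)oxy]-2-methoxy-6-pentyloxan-3-yl trifluoromethanesulfonate (OMe, OTf and pentyl equatorial; OTBS axial)
Conditions: Tf2O, pyridine, CH2Cl2, −20 °C
Reagents that add atoms: trifluoromethanesulfonic anhydride, O=S(=O)(OS(=O)(=O)C(F)(F)F)C(F)(F)F
Why: Sulfonylation of the equatorial C9 alcohol with triflic anhydride and pyridine at low temperature proceeds with retention at C9; the triflate is passed cold through a short silica plug and used at once.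

Step 10
Reactants: 12 (2S,3S,5S,6S)-5-[(tert-butyldimethylsilyl)oxy]-2-methoxy-6-pentyloxan-3-yl trifluoromethanesulfonate; 6 methanol
Product: 14 tert-butyl{[(2S,3S,5R)-5-(dimethoxymethyl)-2-pentyloxolan-3-yl]oxy}dimethylsilane, via methoxy-oxocarbenium ion 13 (not isolated)
Conditions: MeOH, 2,6-di-tert-butyl-4-methylpyridine (2 equiv), 50 °C
Reagents that add atoms: none
Why: In the chair of 12 the equatorial C9–OTf bond lies antiperiplanar to the ring O–C10 bond, so on ionisation the ring oxygen bonds to C9 from the rear while its bond to C10 breaks (a 1,2-oxygen shift through a three-centre O/C9/C10 transition state), leaving the methoxy-stabilised oxocarbenium ion 13, which methanol caps as the dimethyl acetal. The closest known reaction type is the solvolytic ring contraction of pyranoside 2-O-sulfonates (and the nitrous acid deamination of 2-amino-2-deoxypyranosides) to 2,5-anhydro sugar acetals. The oxolane ring (O, C6, C7, C8, C9) closes in a 5-exo-tet sense, the triflate leaving outside the new ring. The only stereocentre changed is C9, inverted from S to R by the stereospecific rear-side attack, which places the acetal arm trans to the C6 pentyl group; C6 and C7 are untouched and C10 ceases to be stereogenic. The step needs oxygen migration to beat direct substitution by methanol, elimination and participation from C7: the equatorial triflate has no antiperiplanar hydrogen, methanol is a weak nucleophile at a carbon flanked by an acetal, the silyl ether cannot participate, and the hindered pyridine only buffers the triflic acid so that silyl ether and acetal survive.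

Step 11
Reactants: 14 tert-butyl{[(2S,3S,5R)-5-(dimethoxymethyl)-2-pentyloxolan-3-yl]oxy}dimethylsilane
Product: 15 (2S,3S,5R)-5-(dimethoxymethyl)-2-pentyloxolan-3-ol
Conditions: TBAF, THF, 0 °C → rt
Reagents that add atoms: none
Why: Fluoride-mediated desilylation frees the C7 hydroxyl; the dimethyl acetal is stable to the basic fluoride.

Step 12
Reactants: 15 (2S,3S,5R)-5-(dimethoxymethyl)-2-pentyloxolan-3-ol; 16 stearoyl chloride (octadecanoyl chloride)
Product: 17 (2S,3S,5R)-5-(dimethoxymethyl)-2-pentyloxolan-3-yl octadecanoate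
Conditions: Et3N, DMAP (cat.), CH2Cl2, 0 °C → rt
Reagents that add atoms: none
Why: DMAP-catalysed acylation of the secondary C7 alcohol with the acid chloride installs the stearate with retention.

Step 13
Reactants: 17 (2S,3S,5R)-5-(dimethoxymethyl)-2-pentyloxolan-3-yl octadecanoate
Product: 18 (2S,3S,5R)-5-formyl-2-pentyloxolan-3-yl octadecanoate
Conditions: TFA/H2O (9:1), CH2Cl2, 0 °C
Reagents that add atoms: water, O
Why: Acid-catalysed acetal hydrolysis unmasks the C10 aldehyde under cold conditions that leave the ester and the C9 centre alone; the aldehyde is used crude.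

Step 14
Reactants: 18 (2S,3S,5R)-5-formyl-2-pentyloxolan-3-yl octadecanoate; 19 9-bromonon-1-ene
Product: 21 (2S,3S,5R)-5-[(1R)-1-hydroxydec-9-en-1-yl]-2-pentyloxolan-3-yl octadecanoate, via non-8-enylmagnesium bromide 20 (not isolated)
Conditions: 19, Mg, Et2O, rt; then 18, MgBr2·OEt2, CH2Cl2, −78 °C; then H2O
Reagents that add atoms: none
Why: Chelation-controlled (Cram chelate) Grignard addition: magnesium bridges the aldehyde oxygen and the ring oxygen, the nucleophile enters from the side of the C9 hydrogen to give the 9,10-threo (10R) carbinol, and at −78 °C the alkyl Grignard reagent adds to the aldehyde far faster than to the hindered secondary stearate.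

Compound list
1 | 2-hexanoylfuran [1-(furan-2-yl)hexan-1-one] | CCCCCC(=O)c1ccco1 | starting material
2 | (S)-1-(furan-2-yl)hexan-1-ol | CCCCC[C@H](O)c1ccco1 | intermediate
3 | (S,Z)-5-hydroxy-4-oxodec-2-enal | CCCCC[C@H](O)C(=O)/C=C\C=O | intermediate (not isolated)
4 | (2S)-6-hydroxy-2-pentyl-2H-pyran-3(6H)-one (both lactol epimers at chain C10) | OC1O[C@@H](CCCCC)C(=O)C=C1 | intermediate
5 | (2R,6S)-5-oxo-6-pentyl-5,6-dihydro-2H-pyran-2-yl 2-methylpropanoate (acyloxy and pentyl cis) | CC(C)C(=O)O[C@H]1O[C@@H](CCCCC)C(=O)C=C1 | intermediate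
6 | methanol | CO | starting material
7 | (2S,6S)-6-methoxy-2-pentyl-2H-pyran-3(6H)-one (methoxy and pentyl cis) | CO[C@H]1O[C@@H](CCCCC)C(=O)C=C1 | intermediate
8 | (2S,5S,6S)-5-(benzyloxy)-6-methoxy-2-pentyloxan-3-one | CO[C@H]1O[C@@H](CCCCC)C(=O)C[C@@H]1OCc2ccccc2 | intermediate
9 | (2S,3S,5S,6S)-5-(benzyloxy)-6-methoxy-2-pentyloxan-3-ol | CO[C@H]1O[C@@H](CCCCC)[C@@H](O)C[C@@H]1OCc2ccccc2 | intermediate
10 | {[(2S,3S,5S,6S)-5-(benzyloxy)-6-methoxy-2-pentyloxan-3-yl]oxy}(tert-butyl)dimethylsilane | CO[C@H]1O[C@@H](CCCCC)[C@@H](O[Si](C)(C)C(C)(C)C)C[C@@H]1OCc2ccccc2 | intermediate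
11 | (2S,3S,5S,6S)-5-[(tert-butyldimethylsilyl)oxy]-2-methoxy-6-pentyloxan-3-ol | CO[C@H]1O[C@@H](CCCCC)[C@@H](O[Si](C)(C)C(C)(C)C)C[C@@H]1O | intermediate
12 | (2S,3S,5S,6S)-5-[(tert-butyldimethylsilyl)oxy]-2-methoxy-6-pentyloxan-3-yl trifluoromethanesulfonate | CO[C@H]1O[C@@H](CCCCC)[C@@H](O[Si](C)(C)C(C)(C)C)C[C@@H]1OS(=O)(=O)C(F)(F)F | intermediate
13 | methoxy-oxocarbenium ion of the contracted ring [(2R,4S,5S)-4-silyloxy-5-pentyloxolan-2-yl]methylidene(methyl)oxonium | C[O+]=C[C@H]1C[C@H](O[Si](C)(C)C(C)(C)C)[C@H](CCCCC)O1 | intermediate (not isolated)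
14 | tert-butyl{[(2S,3S,5R)-5-(dimethoxymethyl)-2-pentyloxolan-3-yl]oxy}dimethylsilane (2,5-trans) | COC(OC)[C@H]1C[C@H](O[Si](C)(C)C(C)(C)C)[C@H](CCCCC)O1 | intermediate
15 | (2S,3S,5R)-5-(dimethoxymethyl)-2-pentyloxolan-3-ol | COC(OC)[C@H]1C[C@H](O)[C@H](CCCCC)O1 | intermediate
16 | stearoyl chloride (octadecanoyl chloride) | CCCCCCCCCCCCCCCCCC(=O)Cl | starting material
17 | (2S,3S,5R)-5-(dimethoxymethyl)-2-pentyloxolan-3-yl octadecanoate | COC(OC)[C@H]1C[C@H](OC(=O)CCCCCCCCCCCCCCCCC)[C@H](CCCCC)O1 | intermediate
18 | (2S,3S,5R)-5-formyl-2-pentyloxolan-3-yl octadecanoate | O=C[C@H]1C[C@H](OC(=O)CCCCCCCCCCCCCCCCC)[C@H](CCCCC)O1 | intermediate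
19 | 9-bromonon-1-ene | C=CCCCCCCCBr | starting material
20 | non-8-enylmagnesium bromide | C=CCCCCCCC[Mg]Br | intermediate (not isolated)
21 | (2S,3S,5R)-5-[(1R)-1-hydroxydec-9-en-1-yl]-2-pentyloxolan-3-yl octadecanoate (CNP0171131.1) | C=CCCCCCCC[C@@H](O)[C@H]1C[C@H](OC(=O)CCCCCCCCCCCCCCCCC)[C@H](CCCCC)O1 | target

Total step count: 14
Longest linear sequence: 14 steps (1 → 21); 16 enters in step 12 and 19 in step 14.

Steps most likely to fail

Step 10 (ring contraction). The ionisation may be overtaken by direct substitution at C9 by methanol or by decomposition of the triflate, or the acid set free may strip the silyl ether. The fallback opens the six-membered ring first and closes the five-membered ring second, without any oxygen shift. It sets out from 11: oxidation of the methyl acetal carbon (mCPBA, BF3·OEt2, CH2Cl2, 0 °C) should give the hydroxy lactone (3S,5S,6S)-5-[(tert-butyldimethylsilyl)oxy]-3-hydroxy-6-pentyloxan-2-one F1. Triflation (Tf2O, pyridine, −20 °C) gives (3S,5S,6S)-5-[(tert-butyldimethylsilyl)oxy]-2-oxo-6-pentyloxan-3-yl trifluoromethanesulfonate F2. With K2CO3 in MeOH at −10 °C methoxide opens the lactone and the freed C6 alkoxide displaces the C9 triflate (5-exo-tet, inversion, the same C9 configuration as in 14) to give methyl (2R,4S,5S)-4-[(tert-butyldimethylsilyl)oxy]-5-pentyloxolane-2-carboxylate F3. DIBAL-H (CH2Cl2, −78 °C) gives (2R,4S,5S)-4-[(tert-butyldimethylsilyl)oxy]-5-pentyloxolane-2-carbaldehyde F4, and HC(OMe)3 with catalytic PPTS in MeOH brings the sequence back to 14.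

Step 5 (oxa-Michael addition). The addition equilibrium may lie too far on the enone side, or the base may epimerise C6 next to the ketone. The fallback brings in the C9 oxygen by oxidation and reductive cleavage and sets out from 7. Nucleophilic epoxidation (H2O2, NaOH, MeOH, −20 °C, anti to methoxy and pentyl) should give the epoxy ketone (1S,2S,4S,6R)-2-methoxy-4-pentyl-3,7-dioxabicyclo[4.1.0]heptan-5-one F5. SmI2 (THF/MeOH, −90 °C) cleaves the C8–O bond α to the ketone and gives (2S,5S,6S)-5-hydroxy-6-methoxy-2-pentyloxan-3-one F6. Acid-catalysed benzylation (benzyl 2,2,2-trichloroacetimidate, cat. TfOH, CH2Cl2/cyclohexane, 0 °C), which avoids base-induced elimination, returns to 8.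

Step 14 (Grignard addition). Facial selectivity may be poor if chelation between the ring oxygen and the aldehyde is incomplete. The fallback sets C10 by reduction instead of by C–C bond formation and sets out from 18. Addition of 20 without additive (THF, −78 °C) gives 21 together with its C10 epimer (2S,3S,5R)-5-[(1S)-1-hydroxydec-9-en-1-yl]-2-pentyloxolan-3-yl octadecanoate F7. Dess–Martin oxidation of the mixture gives the ketone (2S,3S,5R)-5-(dec-9-enoyl)-2-pentyloxolan-3-yl octadecanoate F8. L-Selectride (THF, −78 °C) should then reduce it under Felkin–Anh control, with the ring C–O bond anti to the incoming hydride, to the threo alcohol 21; the stearate is not touched at this temperature.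

Further compounds
F1 | step 10 | (3S,5S,6S)-5-[(tert-butyldimethylsilyl)oxy]-3-hydroxy-6-pentyloxan-2-one | O=C1O[C@@H](CCCCC)[C@@H](O[Si](C)(C)C(C)(C)C)C[C@@H]1O
F2 | step 10 | (3S,5S,6S)-5-[(tert-butyldimethylsilyl)oxy]-2-oxo-6-pentyloxan-3-yl trifluoromethanesulfonate | O=C1O[C@@H](CCCCC)[C@@H](O[Si](C)(C)C(C)(C)C)C[C@@H]1OS(=O)(=O)C(F)(F)F
F3 | step 10 | methyl (2R,4S,5S)-4-[(tert-butyldimethylsilyl)oxy]-5-pentyloxolane-2-carboxylate | COC(=O)[C@H]1C[C@H](O[Si](C)(C)C(C)(C)C)[C@H](CCCCC)O1
F4 | step 10 | (2R,4S,5S)-4-[(tert-butyldimethylsilyl)oxy]-5-pentyloxolane-2-carbaldehyde | O=C[C@H]1C[C@H](O[Si](C)(C)C(C)(C)C)[C@H](CCCCC)O1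
F5 | step 5 | (1S,2S,4S,6R)-2-methoxy-4-pentyl-3,7-dioxabicyclo[4.1.0]heptan-5-one | CO[C@H]1O[C@@H](CCCCC)C(=O)[C@@H]2O[C@H]12
F6 | step 5 | (2S,5S,6S)-5-hydroxy-6-methoxy-2-pentyloxan-3-one | CO[C@H]1O[C@@H](CCCCC)C(=O)C[C@@H]1O
F7 | step 14 | (2S,3S,5R)-5-[(1S)-1-hydroxydec-9-en-1-yl]-2-pentyloxolan-3-yl octadecanoate | C=CCCCCCCC[C@H](O)[C@H]1C[C@H](OC(=O)CCCCCCCCCCCCCCCCC)[C@H](CCCCC)O1
F8 | step 14 | (2S,3S,5R)-5-(dec-9-enoyl)-2-pentyloxolan-3-yl octadecanoate | C=CCCCCCCCC(=O)[C@H]1C[C@H](OC(=O)CCCCCCCCCCCCCCCCC)[C@H](CCCCC)O1
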